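The plan assembles ring B last, on C2 of a finished, benzyl-protected chromone. Ring B is a para-hydroquinone (oxygen at C2' and C5') with OMe at C4' and with C1' bonded to C2, ortho to the C2' oxygen; a carbene–alkyne–CO benzannulation of a terminal alkyne gives exactly this 1,2,4,5-pattern. In one operation a 2-ethynylchromone (supplying C1' and C6'), a methoxy(1-methoxyvinyl)carbene chromium complex (C5', C4', C3') and one CO ligand (C2') are joined through C5'–C6', C1'–C2' and C2'–C3'. The precursor is 5,7-bis(benzyloxy)-2-ethynyl-6,8-dimethoxychromone, built from syringol via a symmetric 2,6-dihydroxyacetophenone; oxidative demethylation and hydrogenation finish the target.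

Key step: step 9

Remark: the target has no stereocentre, so it is a single achiral compound and no stereocontrol is needed. Chromium carbonyl species are written with Cr=C=O ligands, and the η6 complex 16 is written as arene and Cr(CO)3 joined by a dot.

Step 1
Reactants: 1 2,6-dimethoxyphenol (syringol)
Product: 2 2-(benzyloxy)-1,3-dimethoxybenzene
Conditions: BnBr, K2CO3, DMF, 60 °C
Reagents that add atoms: benzyl bromide, BrCc1ccccc1
Why: Williamson etherification of an acidic phenol should be clean, and the benzyl ether both becomes the later 7-O protecting group and turns the ring into a 1,2,3-trialkoxybenzene that directs electrophiles to C4 and C6.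

Step 2
Reactants: 2 2-(benzyloxy)-1,3-dimethoxybenzene
Product: 3 3-(benzyloxy)-1,5-dibromo-2,4-dimethoxybenzene
Conditions: NBS (2.1 equiv), MeCN, 0 °C → rt, dark
Reagents that add atoms: N-bromosuccinimide, O=C1CCC(=O)N1Br
Why: Electrophilic aromatic bromination of a 1,2,3-trialkoxybenzene should go to the two positions ortho to one outer methoxy group and para to the other, because the central, twisted benzyloxy group activates its own para position only weakly, and ionic conditions in the dark spare the benzylic CH2.

Step 3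
Reactants: 3 3-(benzyloxy)-1,5-dibromo-2,4-dimethoxybenzene
Product: 4 5-(benzyloxy)-4,6-dimethoxybenzene-1,3-diol
Conditions: Pd2(dba)3 (cat.), tBuXPhos (cat.), KOH, 1,4-dioxane/H2O, 100 °C, Ar; then aq. HCl
Reagents that add atoms: potassium hydroxide, [K+].[OH-]
Why: Palladium-catalysed C–O cross-coupling of aryl bromides with hydroxide, run twice on the same ring, should give the resorcinol because the bulky biaryl phosphine drives C–O reductive elimination even next to an ortho methoxy group, while the ethers are inert and degassing plus an acid quench protect the electron-rich diol from air.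

Step 4
Reactants: 4 5-(benzyloxy)-4,6-dimethoxybenzene-1,3-diol
Product: 5 1-[4-(benzyloxy)-2,6-dihydroxy-3,5-dimethoxyphenyl]ethan-1-one
Conditions: AcOH, BF3·OEt2, 60 °C; then aq. NaOAc
Reagents that add atoms: acetic acid, CC(=O)O
Why: Friedel–Crafts C-acylation of a phenol (via O-acetate and Fries-type migration) can only occur at the single free position of the penta-oxygenated ring, between the two hydroxyls, and the moderate temperature should leave the benzyl ether in place.

Step 5
Reactants: 5 1-[4-(benzyloxy)-2,6-dihydroxy-3,5-dimethoxyphenyl]ethan-1-one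
Product: 6 1-[4,6-bis(benzyloxy)-2-hydroxy-3,5-dimethoxyphenyl]ethan-1-one
Conditions: BnBr (1.05 equiv), K2CO3, acetone, reflux
Reagents that add atoms: benzyl bromide, BrCc1ccccc1
Why: Williamson etherification should stop at the mono-ether because the two hydroxyls are equivalent and, once one is benzylated, the other is held in a hydrogen bond to the ketone and reacts far more slowly.

Step 6
Reactants: 6 1-[4,6-bis(benzyloxy)-2-hydroxy-3,5-dimethoxyphenyl]ethan-1-one; 7 ethyl 3-(trimethylsilyl)propiolate
Product: 9 5,7-bis(benzyloxy)-6,8-dimethoxy-2-[(trimethylsilyl)ethynyl]-4H-chromen-4-one, via alkynyl 1,3-diketone 8 (not isolated)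
Conditions: LiHMDS (3.2 equiv), THF, −78 °C; then 7, −78 → −20 °C; AcOH; then TsOH·H2O (cat.), PhMe, 60 °C
Reagents that add atoms: none
Why: Crossed Claisen condensation of the phenoxide–enolate dianion with the ester, followed by acid-catalysed cyclodehydration of the o-hydroxyaryl 1,3-diketone, should give the chromone, since the bulky silyl group shields the alkyne terminus from conjugate addition and from 6-endo attack by the enol oxygen.

Step 7
Reactants: 9 5,7-bis(benzyloxy)-6,8-dimethoxy-2-[(trimethylsilyl)ethynyl]-4H-chromen-4-one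
Product: 10 5,7-bis(benzyloxy)-2-ethynyl-6,8-dimethoxy-4H-chromen-4-one
Conditions: TBAF (1.1 equiv), AcOH (1.5 equiv), THF, −20 °C
Reagents that add atoms: none
Why: Fluoride-induced protodesilylation of an alkynylsilane is fast for a conjugated alkyne at low temperature, and the acetic acid buffer protonates the acetylide at once so that no nucleophile adds to the activated alkyne or to C2 of the chromone.

Step 8
Reactants: 11 methyl vinyl ether; 12 chromium hexacarbonyl
Product: 15 pentacarbonyl[methoxy(1-methoxyvinyl)carbene]chromium, via 1-methoxyvinyllithium 13 (not isolated), via lithium acylchromate 14 (not isolated)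
Conditions: t-BuLi, THF, −78 → 0 °C; Cr(CO)6, THF, −78 °C → rt; then Me3OBF4, CH2Cl2, 0 °C
Reagents that add atoms: trimethyloxonium tetrafluoroborate, C[O+](C)C.F[B-](F)(F)F
Why: Fischer carbene synthesis, in which the α-lithiated enol ether adds to a CO ligand and the acylmetalate is O-methylated by Meerwein's salt, is established for α-alkoxyalkenyllithiums such as 2-lithiodihydropyran and should carry over to the acyclic case.

Step 9
Reactants: 10 5,7-bis(benzyloxy)-2-ethynyl-6,8-dimethoxy-4H-chromen-4-one; 15 pentacarbonyl[methoxy(1-methoxyvinyl)carbene]chromium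
Product: 17 5,7-bis(benzyloxy)-2-(2-hydroxy-4,5-dimethoxyphenyl)-6,8-dimethoxy-4H-chromen-4-one, via tricarbonylchromium arene complex 16 (not isolated)
Conditions: 15 (1.5 equiv), THF (0.05 M), 50 °C, Ar; then MeCN, air, rt
Reagents that add atoms: none
Why: Proposed new method: Thermal loss of a cis CO from 15 opens a site for the alkyne, which inserts into the Cr=C bond with its unsubstituted carbon bonding to the carbene carbon (C5'–C6'), and CO insertion into the new vinylcarbene gives an η4-dienylketene whose ketene carbon is bonded to the chromone-bearing carbon (C1'–C2'). Ring B closes by 6π-electrocyclisation of this dienylketene between the ketene carbon and the vinyl CH2 (C2'–C3'), and the cyclohexadienone tautomerises to the phenol held on Cr(CO)3 (16), from which air in MeCN removes the metal. The closest known reaction type is the Dötz benzannulation of alkenyl(alkoxy)carbene chromium complexes with terminal alkynes, including cyclic α-alkoxyalkenyl complexes, whereas a 2-alkynylchromone and the acyclic 1-methoxyvinyl complex have not been used. No stereocentre is formed. The step needs the regiochemistry of insertion, which the size difference between H and the chromonyl group secures by placing the larger group next to the CO-derived carbon, and it needs phenol formation to outrun cyclobutenone or furan formation from the electron-poor alkyne, which an alkenyl rather than aryl carbene with a donor methoxy group on the vinyl unit, THF and moderate dilution should favour.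

Step 10
Reactants: 17 5,7-bis(benzyloxy)-2-(2-hydroxy-4,5-dimethoxyphenyl)-6,8-dimethoxy-4H-chromen-4-one
Product: 18 2-[5,7-bis(benzyloxy)-6,8-dimethoxy-4-oxo-4H-chromen-2-yl]-5-methoxycyclohexa-2,5-diene-1,4-dione
Conditions: PhI(OAc)2, MeCN/H2O, 0 °C
Reagents that add atoms: water, O
Why: Hypervalent-iodine oxidation of a p-methoxyphenol to the p-quinone needs a free phenol to bind iodine(III), so water attacks C5' and methanol is lost only on ring B, while the fully etherified ring A (which a one-electron oxidant such as CAN could attack) and the C4' methoxy group are untouched.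

Step 11
Reactants: 18 2-[5,7-bis(benzyloxy)-6,8-dimethoxy-4-oxo-4H-chromen-2-yl]-5-methoxycyclohexa-2,5-diene-1,4-dione
Product: 19 2-(2,5-dihydroxy-4-methoxyphenyl)-5,7-dihydroxy-6,8-dimethoxy-4H-chromen-4-one
Conditions: H2 (1 atm), 10% Pd/C, EtOAc/MeOH, rt; work-up under Ar
Reagents that add atoms: none
Why: Catalytic hydrogenation should reduce the quinone to the hydroquinone and hydrogenolyse both benzyl ethers in one operation, while the chromone C2=C3 bond, part of a vinylogous ester conjugated to the aryl ring, resists reduction at ambient pressure.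

Compound list
1 | 2,6-dimethoxyphenol (syringol) | COc1cccc(OC)c1O | starting material
2 | 2-(benzyloxy)-1,3-dimethoxybenzene | COc1cccc(OC)c1OCc1ccccc1 | intermediate
3 | 3-(benzyloxy)-1,5-dibromo-2,4-dimethoxybenzene | COc1c(Br)cc(Br)c(OC)c1OCc1ccccc1 | intermediate
4 | 5-(benzyloxy)-4,6-dimethoxybenzene-1,3-diol | COc1c(O)cc(O)c(OC)c1OCc1ccccc1 | intermediate
5 | 1-[4-(benzyloxy)-2,6-dihydroxy-3,5-dimethoxyphenyl]ethan-1-one | CC(=O)c1c(O)c(OC)c(OCc2ccccc2)c(OC)c1O | intermediate
6 | 1-[4,6-bis(benzyloxy)-2-hydroxy-3,5-dimethoxyphenyl]ethan-1-one | CC(=O)c1c(O)c(OC)c(OCc2ccccc2)c(OC)c1OCc1ccccc1 | intermediate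
7 | ethyl 3-(trimethylsilyl)propiolate | CCOC(=O)C#C[Si](C)(C)C | starting material
8 | 1-[4,6-bis(benzyloxy)-2-hydroxy-3,5-dimethoxyphenyl]-5-(trimethylsilyl)pent-4-yne-1,3-dione | C[Si](C)(C)C#CC(=O)CC(=O)c1c(O)c(OC)c(OCc2ccccc2)c(OC)c1OCc1ccccc1 | intermediate (not isolated)
9 | 5,7-bis(benzyloxy)-6,8-dimethoxy-2-[(trimethylsilyl)ethynyl]-4H-chromen-4-one | C[Si](C)(C)C#Cc1cc(=O)c2c(OCc3ccccc3)c(OC)c(OCc3ccccc3)c(OC)c2o1 | intermediate
10 | 5,7-bis(benzyloxy)-2-ethynyl-6,8-dimethoxy-4H-chromen-4-one | C#Cc1cc(=O)c2c(OCc3ccccc3)c(OC)c(OCc3ccccc3)c(OC)c2o1 | intermediate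
11 | methyl vinyl ether | COC=C | starting material
12 | chromium hexacarbonyl | O=C=[Cr](=C=O)(=C=O)(=C=O)(=C=O)=C=O | starting material
13 | 1-methoxyvinyllithium | [Li]C(=C)OC | intermediate (not isolated)
14 | lithium pentacarbonyl[(1-methoxyvinyl)(oxido)carbene]chromate (lithium acylchromate) | [Li+].[O-]C(C(=C)OC)=[Cr](=C=O)(=C=O)(=C=O)(=C=O)=C=O | intermediate (not isolated)
15 | pentacarbonyl[methoxy(1-methoxyvinyl)carbene]chromium | COC(C(=C)OC)=[Cr](=C=O)(=C=O)(=C=O)(=C=O)=C=O | intermediate
16 | tricarbonyl[η6-5,7-bis(benzyloxy)-2-(2-hydroxy-4,5-dimethoxyphenyl)-6,8-dimethoxy-4H-chromen-4-one]chromium, Cr on ring B | COc1cc(O)c(-c2cc(=O)c3c(OCc4ccccc4)c(OC)c(OCc4ccccc4)c(OC)c3o2)cc1OC.O=C=[Cr](=C=O)=C=O | intermediate (not isolated)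
17 | 5,7-bis(benzyloxy)-2-(2-hydroxy-4,5-dimethoxyphenyl)-6,8-dimethoxy-4H-chromen-4-one | COc1cc(O)c(-c2cc(=O)c3c(OCc4ccccc4)c(OC)c(OCc4ccccc4)c(OC)c3o2)cc1OC | intermediate
18 | 2-[5,7-bis(benzyloxy)-6,8-dimethoxy-4-oxo-4H-chromen-2-yl]-5-methoxycyclohexa-2,5-diene-1,4-dione | COC1=CC(=O)C(=CC1=O)c1cc(=O)c2c(OCc3ccccc3)c(OC)c(OCc3ccccc3)c(OC)c2o1 | intermediate
19 | 2-(2,5-dihydroxy-4-methoxyphenyl)-5,7-dihydroxy-6,8-dimethoxy-4H-chromen-4-one | COc1cc(O)c(-c2cc(=O)c3c(O)c(OC)c(O)c(OC)c3o2)cc1O | target

Total step count: 11. Longest linear sequence: 10 (steps 1–7 and 9–11, from syringol); step 8 is a one-step side branch.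

Steps most likely to fail

Step 9. The chromium dienylketene may be diverted before electrocyclisation (four-electron closure to a cyclobutenone, or carbonyl participation to a furan), the terminal alkyne may insert more than once, or the carbene complex may decompose faster than it loses CO. The fallback brings ring B in intact by the classical chalcone route, sets out from acetophenone 6 and rejoins the route at target 19. Commercial methoxyhydroquinone would be bis-benzylated (BnBr, K2CO3, DMF) to 1,4-bis(benzyloxy)-2-methoxybenzene F1. Vilsmeier–Haack formylation (POCl3, DMF) para to the methoxy group should give 2,5-bis(benzyloxy)-4-methoxybenzaldehyde F2. Claisen–Schmidt condensation of this aldehyde with 6 (KOH, EtOH) should give (E)-1-[4,6-bis(benzyloxy)-2-hydroxy-3,5-dimethoxyphenyl]-3-[2,5-bis(benzyloxy)-4-methoxyphenyl]prop-2-en-1-one F3. Oxidative cyclisation (cat. I2, DMSO, 120 °C) should give 5,7-bis(benzyloxy)-2-[2,5-bis(benzyloxy)-4-methoxyphenyl]-6,8-dimethoxy-4H-chromen-4-one F4. Hydrogenolysis of all four benzyl ethers (H2, Pd/C) then gives 19.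

Step 6. The enolate may add in conjugate fashion to the alkynoate instead of at the ester carbonyl, the enolised diketone may close 6-endo onto the alkyne to a 4-pyranone in competition with chromone formation, and silicon may be lost under base or acid. The fallback builds the alkyne from a chromone-2-carboxylate, sets out from 6 and rejoins at alkyne 10, bypassing 9. Condensation of 6 with diethyl oxalate (NaOEt, EtOH) should give ethyl 4-[4,6-bis(benzyloxy)-2-hydroxy-3,5-dimethoxyphenyl]-2,4-dioxobutanoate F5. Without isolation this is cyclised (cat. HCl, EtOH, 60 °C) to ethyl 5,7-bis(benzyloxy)-6,8-dimethoxy-4-oxo-4H-chromene-2-carboxylate F6. NaBH4 (MeOH/THF, 0 °C) should reduce the activated ester to 5,7-bis(benzyloxy)-2-(hydroxymethyl)-6,8-dimethoxy-4H-chromen-4-one F7. Dess–Martin oxidation gives 5,7-bis(benzyloxy)-6,8-dimethoxy-4-oxo-4H-chromene-2-carbaldehyde F8. Seyferth–Gilbert homologation (dimethyl (diazomethyl)phosphonate, KOtBu, THF, −78 °C, no alcohol present) then gives 10.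

Step 3. The second C–O coupling on the electron-rich bromophenoxide may stall, protodebromination may intervene, and the diol may be oxidised by traces of air in the hot alkaline medium. The fallback introduces the oxygens through boron, from dibromide 3 back to diol 4. Miyaura borylation (B2pin2, Pd(dppf)Cl2, KOAc, dioxane, 90 °C) should give 2,2'-[5-(benzyloxy)-4,6-dimethoxy-1,3-phenylene]bis(4,4,5,5-tetramethyl-1,3,2-dioxaborolane) F9. Cold oxidation (H2O2, aq. NaOH, THF, 0 °C, then acid quench) converts both C–B bonds to C–OH and gives 4.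

Further compounds
F1 | step 9 | 1,4-bis(benzyloxy)-2-methoxybenzene | COc1cc(OCc2ccccc2)ccc1OCc1ccccc1
F2 | step 9 | 2,5-bis(benzyloxy)-4-methoxybenzaldehyde | COc1cc(OCc2ccccc2)c(C=O)cc1OCc1ccccc1
F3 | step 9 | (E)-1-[4,6-bis(benzyloxy)-2-hydroxy-3,5-dimethoxyphenyl]-3-[2,5-bis(benzyloxy)-4-methoxyphenyl]prop-2-en-1-one | COc1cc(OCc2ccccc2)c(/C=C/C(=O)c2c(O)c(OC)c(OCc3ccccc3)c(OC)c2OCc2ccccc2)cc1OCc1ccccc1
F4 | step 9 | 5,7-bis(benzyloxy)-2-[2,5-bis(benzyloxy)-4-methoxyphenyl]-6,8-dimethoxy-4H-chromen-4-one | COc1cc(OCc2ccccc2)c(-c2cc(=O)c3c(OCc4ccccc4)c(OC)c(OCc4ccccc4)c(OC)c3o2)cc1OCc1ccccc1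
F5 | step 6 | ethyl 4-[4,6-bis(benzyloxy)-2-hydroxy-3,5-dimethoxyphenyl]-2,4-dioxobutanoate | CCOC(=O)C(=O)CC(=O)c1c(O)c(OC)c(OCc2ccccc2)c(OC)c1OCc1ccccc1
F6 | step 6 | ethyl 5,7-bis(benzyloxy)-6,8-dimethoxy-4-oxo-4H-chromene-2-carboxylate | CCOC(=O)c1cc(=O)c2c(OCc3ccccc3)c(OC)c(OCc3ccccc3)c(OC)c2o1
F7 | step 6 | 5,7-bis(benzyloxy)-2-(hydroxymethyl)-6,8-dimethoxy-4H-chromen-4-one | OCc1cc(=O)c2c(OCc3ccccc3)c(OC)c(OCc3ccccc3)c(OC)c2o1
F8 | step 6 | 5,7-bis(benzyloxy)-6,8-dimethoxy-4-oxo-4H-chromene-2-carbaldehyde | O=Cc1cc(=O)c2c(OCc3ccccc3)c(OC)c(OCc3ccccc3)c(OC)c2o1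
F9 | step 3 | 2,2'-[5-(benzyloxy)-4,6-dimethoxy-1,3-phenylene]bis(4,4,5,5-tetramethyl-1,3,2-dioxaborolane) | COc1c(B2OC(C)(C)C(C)(C)O2)cc(B2OC(C)(C)C(C)(C)O2)c(OC)c1OCc1ccccc1
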